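**Plan**
- Retrosynthesis: cut the stearate C–O bond at O10, then C10–C11 (Grignard addition to an aldehyde), then C2–C3 (cross-metathesis on an allyl group), then O–C6 and C5–C6 together (oxonium ylide [2,3]-shift), and last C6–C7 (diazomethane acylation) and the allyl ether bond.
- Enabling feature: C6 is an ether carbon next to oxygen-bearing C7. With C7 as a ketone, C6 can be a diazo-derived carbenoid that the ether oxygen on C9 captures, and the allyl group on that oxygen becomes C3–C5.
- Forward: C7–C10 come from a β-keto ester and C6 from diazomethane; the oxolane (the only ring: O, C6, C7, C8, C9) closes in step 5; C1–C2, C11–C19 and the stearoyl group follow in that order.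
- Stereochemistry: C9 by Noyori hydrogenation; C6 relayed from C9 (2,5-trans) in the [2,3]-shift; C7 by hydride delivery anti to the C6 chain; C10 by chelation-controlled Grignard addition.

Key step: step 5

Assumption: carbons are numbered along the parent C19 chain (pentyl C1–C5, ring carbons C6–C9, carbinol C10, alkenyl chain C11–C19). Ethereal CH2N2 is prepared beforehand from N-methyl-N-nitroso-p-toluenesulfonamide and KOH and is treated as a reagent.

Step 1
Reactants: 1 ethyl 4-(benzyloxy)-3-oxobutanoate
Product: 2 ethyl (3R)-4-(benzyloxy)-3-hydroxybutanoate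
Conditions: H2 (about 50 atm), RuCl2[(S)-BINAP] (0.2 mol%), EtOH, 100 °C
Reagents that add atoms: none
Why: Noyori asymmetric hydrogenation of a β-keto ester, in which the ester carbonyl chelates ruthenium and the (S)-BINAP ligand should direct hydride to the ketone face that gives the 3R alcohol (R because CH2OBn outranks CH2CO2Et), setting C9; the elevated temperature is chosen so that ester-directed delivery outcompetes coordination by the ether oxygen, and the benzyl ether is inert to the homogeneous catalyst.

Step 2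
Reactants: 2 ethyl (3R)-4-(benzyloxy)-3-hydroxybutanoate; 3 prop-2-enyl 2,2,2-trichloroacetimidate
Product: 4 ethyl (3R)-4-(benzyloxy)-3-(prop-2-enyloxy)butanoate
Conditions: 3 (2 equiv), TfOH (10 mol%), CH2Cl2–cyclohexane, 0 °C → rt
Reagents that add atoms: prop-2-enyl 2,2,2-trichloroacetimidate (3), C=CCOC(=N)C(Cl)(Cl)Cl
Why: Acid-catalysed O-alkylation with a trichloroacetimidate transfers the allyl group without base, so the β-hydroxy ester can neither retro-aldolise nor eliminate and C9 is untouched.

Step 3
Reactants: 4 ethyl (3R)-4-(benzyloxy)-3-(prop-2-enyloxy)butanoate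
Product: 5 (3R)-4-(benzyloxy)-3-(prop-2-enyloxy)butanoic acid
Conditions: LiOH·H2O, THF–H2O, 0 °C → rt; then 1 M HCl to pH 3
Reagents that add atoms: lithium hydroxide, [Li+].[OH-]
Why: Ester saponification with LiOH at low temperature should outpace E1cB loss of the β-allyloxy group, so the stereocentre is carried through unchanged.

Step 4
Reactants: 5 (3R)-4-(benzyloxy)-3-(prop-2-enyloxy)butanoic acid
Product: 7 (4R)-5-(benzyloxy)-1-diazo-4-(prop-2-enyloxy)pentan-2-one, via mixed anhydride 6 (not isolated)
Conditions: i-BuOCOCl, Et3N, Et2O, −20 °C; then CH2N2 (excess, Et2O), 0 °C → rt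
Reagents that add atoms: diazomethane, C=[N+]=[N-]
Why: Acylation of diazomethane by a mixed carbonic anhydride (the first half of an Arndt–Eistert sequence) gives the α-diazoketone and adds C6 without an acid chloride or free HCl that could attack the allyl ether or the diazo group.

Step 5
Reactants: 7 (4R)-5-(benzyloxy)-1-diazo-4-(prop-2-enyloxy)pentan-2-one
Product: 10 (2S,5R)-5-[(benzyloxy)methyl]-2-(prop-2-enyl)oxolan-3-one, via copper carbenoid 8 (not isolated), via oxonium ylide 9 (not isolated)
Conditions: Cu(acac)2 (10 mol%), THF, reflux, slow addition of 7 at high dilution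
Reagents that add atoms: none
Why: Cu(acac)2 (divalent copper) decomposes the diazoketone with loss of N2 to an electrophilic copper carbenoid at C6 (8), a lone pair of the allyl ether oxygen on C9 adds to it to give the five-membered cyclic oxonium ylide 9, and a suprafacial [2,3]-sigmatropic shift then carries the allyl group from oxygen to C6, so that O–C6 and C5–C6 form while the old O–allyl bond breaks. The reaction type is the copper-catalysed tandem oxonium ylide formation and [2,3]-rearrangement of allyl ethers tethered to diazoketones, an established entry to 2-allyl-oxolan-3-ones. The one ring closed is the oxolanone (O, C6, C7, C8, C9), closed by intramolecular attack of oxygen on the carbenoid carbon in a five-membered (formally 5-exo) mode, which should be preferred over the six-membered ylide that the benzyl ether oxygen could form. The new stereocentre C6 is controlled by C9: in the envelope-shaped ylide the O-allyl group should sit anti to the benzyloxymethyl group and is delivered to the face of C6 on which it sits on oxygen, giving the 2,5-trans (2S,5R) ketone. The step needs this trans diastereoselectivity, secured by the C9 substituent, and chemoselectivity for ylide formation over C–H insertion and carbene dimerisation, secured by the acetylacetonate copper catalyst and slow addition.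

Step 6
Reactants: 10 (2S,5R)-5-[(benzyloxy)methyl]-2-(prop-2-enyl)oxolan-3-one
Product: 11 (2S,3S,5R)-5-[(benzyloxy)methyl]-2-(prop-2-enyl)oxolan-3-ol
Conditions: LiBH(s-Bu)3, THF, −78 °C; then sat. aq NH4Cl
Reagents that add atoms: none
Why: Diastereoselective ketone reduction with a bulky trialkylborohydride, in which hydride should approach C7 from the face opposite the adjacent C6 allyl group so that the hydroxyl ends up cis to that chain (7S).

Step 7
Reactants: 11 (2S,3S,5R)-5-[(benzyloxy)methyl]-2-(prop-2-enyl)oxolan-3-ol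
Product: 12 tert-butyl{[(2S,3S,5R)-5-[(benzyloxy)methyl]-2-(prop-2-enyl)oxolan-3-yl]oxy}dimethylsilane
Conditions: TBSCl, imidazole, DMF, rt
Reagents that add atoms: tert-butyldimethylsilyl chloride, CC(C)(C)[Si](C)(C)Cl
Why: Standard imidazole-mediated silylation of a secondary alcohol; the TBS ether masks O7 through hydrogenation, Grignard addition and acylation and can be removed last without touching the ester or the terminal alkene.

Step 8
Reactants: 12 tert-butyl{[(2S,3S,5R)-5-[(benzyloxy)methyl]-2-(prop-2-enyl)oxolan-3-yl]oxy}dimethylsilane; 13 (Z)-hex-3-ene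
Product: 14 tert-butyl{[(2S,3S,5R)-5-[(benzyloxy)methyl]-2-(pent-2-en-1-yl)oxolan-3-yl]oxy}dimethylsilane (E/Z mixture)
Conditions: 13 (10 equiv), second-generation Grubbs catalyst RuCl2(=CHPh)(H2IMes)(PCy3) (5 mol%), CH2Cl2, 40 °C
Reagents that add atoms: (Z)-hex-3-ene (13), CC/C=C\CC
Why: Olefin cross-metathesis of the terminal alkene with an excess of a symmetrical internal alkene adds C1–C2 and releases volatile but-1-ene; the alkene geometry is irrelevant because the double bond is hydrogenated next.

Step 9
Reactants: 14 tert-butyl{[(2S,3S,5R)-5-[(benzyloxy)methyl]-2-(pent-2-en-1-yl)oxolan-3-yl]oxy}dimethylsilane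
Product: 15 [(2R,4S,5S)-4-{[tert-butyl(dimethyl)silyl]oxy}-5-pentyloxolan-2-yl]methanol
Conditions: H2 (1 atm), Pd(OH)2/C, EtOAc, rt
Reagents that add atoms: none
Why: Heterogeneous catalytic hydrogenation saturates the pentenyl chain and hydrogenolyses the benzyl ether in one operation, and running it in EtOAc should keep the TBS ether intact; no stereocentre is involved.

Step 10
Reactants: 15 [(2R,4S,5S)-4-{[tert-butyl(dimethyl)silyl]oxy}-5-pentyloxolan-2-yl]methanol
Product: 16 (2R,4S,5S)-4-{[tert-butyl(dimethyl)silyl]oxy}-5-pentyloxolane-2-carbaldehyde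
Conditions: Dess–Martin periodinane, CH2Cl2, 0 °C → rt; crude aldehyde used at once
Reagents that add atoms: none
Why: Dess–Martin oxidation converts the primary alcohol to the aldehyde under nearly neutral conditions, which should avoid epimerisation of the α-alkoxy centre C9.

Step 11
Reactants: 17 9-bromonon-1-ene
Product: 18 non-8-enylmagnesium bromide (Et2O solution, titrated)
Conditions: Mg turnings, I2 (cat.), Et2O, reflux
Reagents that add atoms: magnesium, [Mg]
Why: Grignard reagent formation by magnesium insertion into a primary alkyl bromide; the remote terminal alkene is too far away to cyclise onto the forming organometallic.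

Step 12
Reactants: 16 (2R,4S,5S)-4-{[tert-butyl(dimethyl)silyl]oxy}-5-pentyloxolane-2-carbaldehyde; 18 non-8-enylmagnesium bromide
Product: 19 (1R)-1-[(2R,4S,5S)-4-{[tert-butyl(dimethyl)silyl]oxy}-5-pentyloxolan-2-yl]dec-9-en-1-ol
Conditions: MgBr2·OEt2, CH2Cl2, −78 °C; then 18 (Et2O), −78 °C; sat. aq NH4Cl
Reagents that add atoms: non-8-enylmagnesium bromide (18), C=CCCCCCCC[Mg]Br
Why: Chelation-controlled (Cram chelate) Grignard addition to an α-alkoxy aldehyde, in which magnesium bridges the aldehyde oxygen and the ring oxygen and the alkyl group should add to the chelate face bearing H rather than ring carbon C8, giving the threo (9R,10R) carbinol.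

Step 13
Reactants: 19 (1R)-1-[(2R,4S,5S)-4-{[tert-butyl(dimethyl)silyl]oxy}-5-pentyloxolan-2-yl]dec-9-en-1-ol; 20 octadecanoyl chloride
Product: 21 (1R)-1-[(2R,4S,5S)-4-{[tert-butyl(dimethyl)silyl]oxy}-5-pentyloxolan-2-yl]dec-9-en-1-yl octadecanoate
Conditions: 20, pyridine, DMAP (cat.), CH2Cl2, 0 °C → rt
Reagents that add atoms: octadecanoyl chloride (20), CCCCCCCCCCCCCCCCCC(=O)Cl
Why: DMAP-catalysed acylation of the secondary alcohol with an acid chloride engages only the O–H bond, so C10 keeps its configuration, and O7 is blocked as its silyl ether.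

Step 14
Reactants: 21 (1R)-1-[(2R,4S,5S)-4-{[tert-butyl(dimethyl)silyl]oxy}-5-pentyloxolan-2-yl]dec-9-en-1-yl octadecanoate
Product: 22 (1R)-1-[(2R,4S,5S)-4-hydroxy-5-pentyloxolan-2-yl]dec-9-en-1-yl octadecanoate
Conditions: HF·pyridine, THF, 0 °C → rt
Reagents that add atoms: none
Why: Fluoride-mediated desilylation under acidic conditions removes the TBS group without generating an alkoxide that could cleave the ester or move the acyl group from O10 to O7.

**Compound list**
1 | ethyl 4-(benzyloxy)-3-oxobutanoate | CCOC(=O)CC(=O)COCc1ccccc1 | starting material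
2 | ethyl (3R)-4-(benzyloxy)-3-hydroxybutanoate | CCOC(=O)C[C@@H](O)COCc1ccccc1 | intermediate
3 | prop-2-enyl 2,2,2-trichloroacetimidate | C=CCOC(=N)C(Cl)(Cl)Cl | starting material
4 | ethyl (3R)-4-(benzyloxy)-3-(prop-2-enyloxy)butanoate | CCOC(=O)C[C@@H](OCC=C)COCc1ccccc1 | intermediate
5 | (3R)-4-(benzyloxy)-3-(prop-2-enyloxy)butanoic acid | OC(=O)C[C@@H](OCC=C)COCc1ccccc1 | intermediate
6 | (3R)-4-(benzyloxy)-3-(prop-2-enyloxy)butanoic 2-methylpropyl carbonic anhydride (formed in the flask, not isolated) | CC(C)COC(=O)OC(=O)C[C@@H](OCC=C)COCc1ccccc1 | intermediate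
7 | (4R)-5-(benzyloxy)-1-diazo-4-(prop-2-enyloxy)pentan-2-one | [N-]=[N+]=CC(=O)C[C@@H](OCC=C)COCc1ccccc1 | intermediate
8 | [(4R)-5-(benzyloxy)-2-oxo-4-(prop-2-enyloxy)pentylidene]copper, the copper carbenoid at C6 (ligands on copper not drawn; formed in the flask, not isolated) | [Cu]=CC(=O)C[C@@H](OCC=C)COCc1ccccc1 | intermediate
9 | (5R)-5-[(benzyloxy)methyl]-3-oxo-1-(prop-2-enyl)oxolan-1-ium-2-ide, the cyclic oxonium ylide (formed in the flask, not isolated) | C=CC[O+]1[CH-]C(=O)C[C@@H]1COCc1ccccc1 | intermediate
10 | (2S,5R)-5-[(benzyloxy)methyl]-2-(prop-2-enyl)oxolan-3-one | c1ccccc1COC[C@H]1CC(=O)[C@H](CC=C)O1 | intermediate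
11 | (2S,3S,5R)-5-[(benzyloxy)methyl]-2-(prop-2-enyl)oxolan-3-ol | c1ccccc1COC[C@H]1C[C@H](O)[C@H](CC=C)O1 | intermediate
12 | tert-butyl{[(2S,3S,5R)-5-[(benzyloxy)methyl]-2-(prop-2-enyl)oxolan-3-yl]oxy}dimethylsilane | c1ccccc1COC[C@H]1C[C@H](O[Si](C)(C)C(C)(C)C)[C@H](CC=C)O1 | intermediate
13 | (Z)-hex-3-ene | CC/C=C\CC | starting material
14 | tert-butyl{[(2S,3S,5R)-5-[(benzyloxy)methyl]-2-(pent-2-en-1-yl)oxolan-3-yl]oxy}dimethylsilane (E/Z mixture) | c1ccccc1COC[C@H]1C[C@H](O[Si](C)(C)C(C)(C)C)[C@H](CC=CCC)O1 | intermediate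
15 | [(2R,4S,5S)-4-{[tert-butyl(dimethyl)silyl]oxy}-5-pentyloxolan-2-yl]methanol | OC[C@H]1C[C@H](O[Si](C)(C)C(C)(C)C)[C@H](CCCCC)O1 | intermediate
16 | (2R,4S,5S)-4-{[tert-butyl(dimethyl)silyl]oxy}-5-pentyloxolane-2-carbaldehyde | O=C[C@H]1C[C@H](O[Si](C)(C)C(C)(C)C)[C@H](CCCCC)O1 | intermediate
17 | 9-bromonon-1-ene | C=CCCCCCCCBr | starting material
18 | non-8-enylmagnesium bromide | C=CCCCCCCC[Mg]Br | intermediate
19 | (1R)-1-[(2R,4S,5S)-4-{[tert-butyl(dimethyl)silyl]oxy}-5-pentyloxolan-2-yl]dec-9-en-1-ol | C=CCCCCCCC[C@@H](O)[C@H]1C[C@H](O[Si](C)(C)C(C)(C)C)[C@H](CCCCC)O1 | intermediate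
20 | octadecanoyl chloride (stearoyl chloride) | CCCCCCCCCCCCCCCCCC(=O)Cl | starting material
21 | (1R)-1-[(2R,4S,5S)-4-{[tert-butyl(dimethyl)silyl]oxy}-5-pentyloxolan-2-yl]dec-9-en-1-yl octadecanoate | C=CCCCCCCC[C@@H](OC(=O)CCCCCCCCCCCCCCCCC)[C@H]1C[C@H](O[Si](C)(C)C(C)(C)C)[C@H](CCCCC)O1 | intermediate
22 | (1R)-1-[(2R,4S,5S)-4-hydroxy-5-pentyloxolan-2-yl]dec-9-en-1-yl octadecanoate | C=CCCCCCCC[C@@H](OC(=O)CCCCCCCCCCCCCCCCC)[C@H]1C[C@H](O)[C@H](CCCCC)O1 | target

**Step count**
Total: 14 steps. Longest linear sequence: 13 steps (steps 1–10 and 12–14, from 1); step 11 prepares the Grignard reagent on the side.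

**Steps most likely to fail**

Step 5. The carbenoid may be diverted before or instead of the [2,3]-shift: C–H insertion, carbene dimerisation, or ylide formation at the benzyl ether oxygen followed by a [1,2]-benzyl shift. The trans relay from C9 to C6 may also be incomplete. The fallback generates the same α-oxo carbene from an alkyne and avoids the diazoketone. It sets out from ester 4. Half-reduction with i-Bu2AlH in CH2Cl2 at −78 °C should give (3R)-4-(benzyloxy)-3-(prop-2-enyloxy)butanal F1. Ohira–Bestmann homologation (dimethyl (1-diazo-2-oxopropyl)phosphonate, K2CO3, MeOH) should convert it to ({[(2R)-2-(prop-2-enyloxy)pent-4-yn-1-yl]oxy}methyl)benzene F2. Gold-catalysed alkyne oxidation (Ph3PAuNTf2, monovalent gold; 8-methylquinoline N-oxide; 1,2-dichloroethane, rt) should place oxygen on the internal alkyne carbon and give the [(4R)-5-(benzyloxy)-2-oxo-4-(prop-2-enyloxy)pentylidene](triphenylphosphine)gold cation F3. This carbene is expected to be trapped by the allyl ether oxygen as the ylide 9 and to rearrange as in the main route. The fallback comes back to the route at oxolanone 10.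

Step 12. Chelation may not dominate over Felkin-type addition, so facial selectivity at C10 could be poor and the erythro carbinol would contaminate 19. The fallback sets the centre by reduction instead of addition. It sets out from aldehyde 16. Addition of 18 in THF without a Lewis acid should give 19 mixed with (1S)-1-[(2R,4S,5S)-4-{[tert-butyl(dimethyl)silyl]oxy}-5-pentyloxolan-2-yl]dec-9-en-1-ol F4. Dess–Martin oxidation of the mixture should converge both epimers on 1-[(2R,4S,5S)-4-{[tert-butyl(dimethyl)silyl]oxy}-5-pentyloxolan-2-yl]dec-9-en-1-one F5. Reduction with LiBH(s-Bu)3 in THF at −78 °C is expected to follow the Felkin–Anh model (hydride anti to the ring C–O bond) and give the threo alcohol. The fallback comes back to the route at 19.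

Step 6. The benzyloxymethyl group at C9 lies across the ring on the face that hydride must use, so facial selectivity at C7 could erode and the 2,3-trans alcohol would form. The fallback corrects the centre by inversion. It sets out from ketone 10. Reduction with NaBH4 in MeOH at 0 °C and separation should give, beside 11, (2S,3R,5R)-5-[(benzyloxy)methyl]-2-(prop-2-enyl)oxolan-3-ol F6. Mitsunobu inversion (4-nitrobenzoic acid, PPh3, diisopropyl azodicarboxylate, THF) should give (2S,3S,5R)-5-[(benzyloxy)methyl]-2-(prop-2-enyl)oxolan-3-yl 4-nitrobenzoate F7. Methanolysis with K2CO3 in MeOH should release the cis alcohol. The fallback comes back to the route at 11.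

**Further compounds**
F1 | step 5 | (3R)-4-(benzyloxy)-3-(prop-2-enyloxy)butanal | O=CC[C@@H](OCC=C)COCc1ccccc1
F2 | step 5 | ({[(2R)-2-(prop-2-enyloxy)pent-4-yn-1-yl]oxy}methyl)benzene | C#CC[C@@H](OCC=C)COCc1ccccc1
F3 | step 5 | [(4R)-5-(benzyloxy)-2-oxo-4-(prop-2-enyloxy)pentylidene](triphenylphosphine)gold cation | O=C(C=[Au][P+](c1ccccc1)(c1ccccc1)c1ccccc1)C[C@@H](OCC=C)COCc1ccccc1
F4 | step 12 | (1S)-1-[(2R,4S,5S)-4-{[tert-butyl(dimethyl)silyl]oxy}-5-pentyloxolan-2-yl]dec-9-en-1-ol | C=CCCCCCCC[C@H](O)[C@H]1C[C@H](O[Si](C)(C)C(C)(C)C)[C@H](CCCCC)O1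
F5 | step 12 | 1-[(2R,4S,5S)-4-{[tert-butyl(dimethyl)silyl]oxy}-5-pentyloxolan-2-yl]dec-9-en-1-one | C=CCCCCCCCC(=O)[C@H]1C[C@H](O[Si](C)(C)C(C)(C)C)[C@H](CCCCC)O1
F6 | step 6 | (2S,3R,5R)-5-[(benzyloxy)methyl]-2-(prop-2-enyl)oxolan-3-ol | c1ccccc1COC[C@H]1C[C@@H](O)[C@H](CC=C)O1
F7 | step 6 | (2S,3S,5R)-5-[(benzyloxy)methyl]-2-(prop-2-enyl)oxolan-3-yl 4-nitrobenzoate | c1ccccc1COC[C@H]1C[C@H](OC(=O)c2ccc(cc2)[N+](=O)[O-])[C@H](CC=C)O1
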